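## Analysis of the target

The target joins two bicycles through a single C–C bond: a cis-fused bicyclo[5.3.0]decane (hydroazulene) and a 2,7-dioxabicyclo[3.2.1]octan-3-one. In the hydroazulene, the seven-membered ring carries an exocyclic methylene on the carbon next to one ring-fusion CH and a gem-dimethyl carbon next to the other. The cyclopentane holds a quaternary methyl carbon that is bonded to the methylene-side ring-fusion CH and, outside the ring, to the one-carbon bridge of the dioxabicycle. There are eight stereocentres. The two ring-fusion hydrogens are cis and lie on the cyclopentane face that carries the bond to the dioxabicycle, with the methyl on the other face. In the dioxabicycle the acetal bridgehead, the bridge CH (hydroazulenyl group on the side of the lactone bridge), the carbon bridgehead, the ester-bearing oxolane carbon (ester exo) and the acetoxy carbon (acetoxy turned away from the hydroazulenyl group) are all defined. Sensitive groups are the acylal (lactone acetal), the 1,1-disubstituted exocyclic alkene (isomerised or protonated by protic acid), the acetate α to the lactone carbonyl and the epimerisable α-alkoxy ester. The difficulty lies in the quaternary carbon flanked by two CH stereocentres, in a cis ring fusion next to a carbon that must pass through the ketone stage, and in a densely oxygenated bicycle that offers no remote handle. The strategy rests on one feature: the methylene carbon, the ring-fusion CH, the quaternary carbon, the bridge CH and the acetal carbon form a 1,5-pair of carbonyl-level carbons with a methyl-bearing quaternary carbon in the middle. This is the pattern left by opening a cyclobutane made from a 2-(acyloxymethylene) ketone and an isopropenyl group.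

## Retrosynthetic reasoning

**Acetoxy group (27 ⇒ 26 ⇒ 24).** The C–O bond at the carbon between lactone carbonyl and carbon bridgehead is cut first. An acetate α to an acylal lactone is the most base-labile element and should be made last. In the rigid bicycle 24 the hydroazulenyl group on the one-carbon bridge shields one face of the lactone enolate, so oxygen should enter from the other face, a control that an open chain would not give.

**Acylal C–O bond (24 ⇒ 23).** The bond between the acetal carbon and the acyl oxygen is cut, which gives the oxolane methyl acetal 23 with a tert-butyl acetate arm. The forward step has to ionise the acetal and let the ester close onto the cation. Only the face that carries the arm can be reached, so the acetal configuration corrects itself.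

**Bridge carbon to bridgehead carbon (23 ⇒ 22 ⇒ 18 + 21).** This bond joins two CH stereocentres beside the quaternary carbon. A radical closure tolerates the congestion, and tethering through the acetal oxygen makes it a 5-exo ring closure. The cut divides the molecule into the hydroazulene enol ether 18 and the five-carbon hydroxy diester 21. The one stereocentre of 21 comes from 19 and relays to the two new ones. 21 itself is the cross-metathesis product of 19 and 20.

**Functional groups on the hydroazulene (18 ⇒ 17 ⇒ 16 ⇒ 15).** The enol ether is traced to a dimethyl acetal and the methylene to a ketone, which uncovers the 1,5-keto aldehyde 15. The order is dictated: the aldehyde must be masked during methylenation, and the ketone must be gone before oxocarbenium chemistry and strong base are used.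

**Key disconnection (15 ⇒ 13 ⇒ 12).** Reconnecting the aldehyde carbon to the ketone α-carbon (an aldol bond) gives the cyclobutanol 14 and its acetate 13. The cyclobutane is then cut across two bonds: α-carbon to methyl-bearing carbon, and acetoxy carbon to CH2. This leads to the enol acetate 12, whose isopropenyl group hangs on a three-atom tether. These two bonds are chosen because they create the quaternary carbon and the cyclopentane in one step. Their configuration is enforced by ring strain and tether length and not by a reagent. The sacrificial cyclobutane then delivers the ketone and the aldehyde arm exactly where they are needed.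

**Formyl carbon and side chain (12 ⇒ 11 ⇒ 9 ⇒ 5 + 6).** The formyl carbon sits on the α-carbon next to the stereocentre, the more hindered α-position. It can only be placed through a regiodefined enolate, and a conjugate addition supplies exactly that. Cutting the side chain at the ring β-carbon gives enone 5 and bromide 6. A chiral copper catalyst sets the single stereocentre from which all hydroazulene stereocentres derive.

**Seven-membered ring (5 ⇒ 3 ⇒ 2 ⇒ 1).** The ring is made from a six-membered one by one-carbon insertion between the carbonyl carbon and the enol ether carbon. Conjugate methylation of 1 with O-silylation places the gem-dimethyl group and fixes the enol ether regiochemistry in the same operation, so the new alkene of 5 ends next to the quaternary carbon.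

## Alternatives that were turned down

**Alternative 1:** The seven-membered ring is cut at the ring-fusion CH–CH bond and at the bond between the methylene-bearing carbon and its ring CH2 neighbour. In the forward sense the open-chain allene–vinylcyclopropane A1 would cycloisomerise under rhodium catalysis, a (5+2) process, to the bicyclic diene A2.
- For it: both carbocycles close at once and the exocyclic methylene is present from the start. No epimerisable ketone ever sits next to the ring fusion. On this point it is stronger than the chosen route, which must pass steps 8 and 10 without epimerisation.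
- Against it: A2 carries a ring alkene with one methyl where the target has a gem-dimethyl carbon. A trisubstituted alkene would have to be hydromethylated beside a more accessible 1,1-disubstituted one.
- Against it: the quaternary stereocentre of A1 is acyclic and bears three similar carbon chains, so it is hard to make as a single enantiomer. The cis fusion and its relation to that centre would rest on 1,2-induction between a methyl and a silyloxyethyl group of similar size.
- Comparison: the chosen strategy has the gem-dimethyl group from step 1 and sets the quaternary carbon intramolecularly under geometric constraint. It pays for this with one ketone stage.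

**Alternative 2:** The bond between the bridge carbon and the carbon bridgehead is cut. In the forward sense the secondary bromide A3 would give, in a silane-mediated radical chain, a radical beside the quaternary carbon that closes onto the enoate to the oxolane A4.
- For it: the step is convergent, sets two stereocentres and installs the acetate arm. On this point it is as strong as the chosen route, which forms the same bond in the same way in steps 13 and 14.
- Against it: as the step that defines a strategy it leaves the real problem open. A3 already contains the cis-hydroazulene with its quaternary carbon.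
- Against it: the uncertain relation between the bridge carbon and the new CH would be the central risk, two steps from the end on the most valuable intermediate.
- Comparison: the chosen strategy supplies the hydroazulene that A3 presupposes and keeps this closure as a late, subordinate step.

**Alternative 3:** Two bonds are cut, ketone carbon to ring-fusion CH and quaternary carbon to bridge carbon. In the forward sense the acyl radical from selenoester A5 would close the seven-membered ring on the cyclopentene CH. The tertiary radical so formed would add to the β-carbon of the acetoxy enone A6 to give A7.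
- For it: this is the most convergent plan, and it makes the most hindered bond at a tertiary radical, which suits congested bonds. On both points it is stronger than the chosen route.
- Against it: a seven-membered acyl-radical closure is slow and competes with reduction. The cis ring fusion is fixed in that irreversible step with nothing to enforce it.
- Against it: the intermolecular capture must beat hydrogen transfer and must choose the right face of both partners.
- Against it: A7 holds two ketones that must be told apart, one to be methylenated and one to be opened oxidatively to the lactone acetal, so a long endgame follows.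
- Comparison: the chosen strategy has an intramolecular key step whose stereochemistry is dictated by ring strain, and it carries only one ketone.

Key step: step 7

Assumption: methyl (R)-2-hydroxybut-3-enoate 19 is bought as the single enantiomer; where only the racemate is offered it is resolved by lipase-catalysed acylation before use.

Remark: enol acetate 12 and enol ether 18 are drawn as E isomers; the Z isomers react in the same way and need not be removed.

## Route

Step 1
Reactants: 1 3-methylcyclohex-2-en-1-one
Product: 2 3,3-dimethyl-1-(trimethylsilyloxy)cyclohex-1-ene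
Conditions: MeMgBr, CuI·2LiCl (5 mol %), Me3SiCl, THF, −40 → 0 °C
Reagents that add atoms: methylmagnesium bromide, C[Mg]Br; chlorotrimethylsilane, C[Si](C)(C)Cl
Why: Copper-catalysed conjugate addition of a Grignard reagent, accelerated by the silyl chloride, which traps the enolate on oxygen; the enol ether double bond is thereby fixed on the side of the new gem-dimethyl carbon, as the ring expansion requires. No stereocentre is formed.

Step 2
Reactants: 2 3,3-dimethyl-1-(trimethylsilyloxy)cyclohex-1-ene
Product: 3 5,5-dimethyl-1-(trimethylsilyloxy)bicyclo[4.1.0]heptane (racemic)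
Conditions: Et2Zn, CH2I2, CH2Cl2, 0 °C → rt
Reagents that add atoms: diiodomethane, ICI
Why: Furukawa-modified Simmons–Smith cyclopropanation; the electron-rich silyl enol ether is a good acceptor for the zinc carbenoid. The racemic stereocentres disappear in step 3.

Step 3
Reactants: 3 5,5-dimethyl-1-(trimethylsilyloxy)bicyclo[4.1.0]heptane
Product: 5 4,4-dimethylcyclohept-2-en-1-one, via 3-chloro-4,4-dimethylcycloheptan-1-one 4 (not isolated)
Conditions: FeCl3, DMF, 0 °C → rt; then NaOAc, MeOH, reflux
Reagents that add atoms: none
Why: Saegusa-type oxidative ring expansion: one-electron oxidation by FeCl3 opens the ring-fusion bond of the siloxycyclopropane to a β-keto radical that is chlorinated, and sodium acetate then eliminates HCl to the conjugated enone. The inserted CH2 lies between the carbonyl carbon and the carbon next to the gem-dimethyl group, so the alkene points toward the quaternary carbon.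

Step 4
Reactants: 5 4,4-dimethylcyclohept-2-en-1-one; 6 4-bromo-2-methylbut-1-ene
Product: 9 (3R)-4,4-dimethyl-3-(3-methylbut-3-en-1-yl)-1-(trimethylsilyloxy)cyclohept-1-ene, via (3-methylbut-3-en-1-yl)magnesium bromide 7 (not isolated), via bromomagnesium enolate 8 (not isolated)
Conditions: 6, Mg, Et2O; then 5, CuBr·SMe2 (5 mol %), (R)-1-[(S)-2-(diphenylphosphino)ferrocenyl]ethyldicyclohexylphosphine or its enantiomer (6 mol %, the enantiomer that gives the 3R adduct), t-BuOMe, −78 °C; then Me3SiCl, Et3N, DMPU, −78 → 0 °C
Reagents that add atoms: chlorotrimethylsilane, C[Si](C)(C)Cl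
Why: Copper-catalysed enantioselective conjugate addition of a Grignard reagent to a cyclic enone; the chiral diphosphine–copper complex selects the enone face and so sets the one stereocentre. O-silylation preserves the enolate regiochemistry at the α-carbon next to that stereocentre.

Step 5
Reactants: 9 (3R)-4,4-dimethyl-3-(3-methylbut-3-en-1-yl)-1-(trimethylsilyloxy)cyclohept-1-ene
Product: 11 (3S,2Z)-2-(hydroxymethylene)-4,4-dimethyl-3-(3-methylbut-3-en-1-yl)cycloheptan-1-one, via lithium enolate 10 (not isolated)
Conditions: MeLi, THF, 0 °C; then CF3CH2OCHO, −78 °C; aqueous work-up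
Reagents that add atoms: 2,2,2-trifluoroethyl formate, O=COCC(F)(F)F
Why: Methyllithium cleaves the Si–O bond to the regiodefined lithium enolate, which is C-formylated by the activated formate (crossed Claisen condensation) before it can equilibrate to the less hindered enolate. The descriptor changes from R to S only because the priorities change.

Step 6
Reactants: 11 (3S,2Z)-2-(hydroxymethylene)-4,4-dimethyl-3-(3-methylbut-3-en-1-yl)cycloheptan-1-one
Product: 12 (3S,2E)-2-(acetoxymethylene)-4,4-dimethyl-3-(3-methylbut-3-en-1-yl)cycloheptan-1-one
Conditions: Ac2O, Et3N, DMAP (5 mol %), CH2Cl2, 0 °C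
Reagents that add atoms: acetic anhydride, CC(=O)OC(C)=O
Why: O-acylation of the enolised β-keto aldehyde at the aldehyde-derived oxygen; it fixes the chromophore as the exocyclic C=C conjugated with the ring ketone.

Step 7
Reactants: 12 (3S,2E)-2-(acetoxymethylene)-4,4-dimethyl-3-(3-methylbut-3-en-1-yl)cycloheptan-1-one
Product: 13 tricyclic acetoxycyclobutane photoadduct (5-7 and 5-4 ring fusions cis; acetoxy carbon as a mixture of epimers)
Conditions: hν (350 nm, Pyrex), cyclohexane (0.01 M), degassed, rt
Reagents that add atoms: none
Why: Excitation of the enone and intersystem crossing give a triplet that adds to the tethered alkene stepwise through a 1,4-biradical, the mechanism of enone–alkene [2+2] photocycloaddition; the closest known reaction type is the intramolecular De Mayo reaction of enol esters of β-dicarbonyl compounds that carry an alkene on a three-atom tether. The cyclopentane closes first, by 1,5-bonding of the enone α-carbon to the methyl-bearing alkene carbon (5-exo mode, the rule of five for 1,6-dienes), and the cyclobutane then closes by combination of the acetoxy-substituted radical with the primary radical at the former alkene terminus. The α-carbon becomes a stereocentre whose new bond must lie on the ring face that carries the tether, because three atoms cannot span the other face, so the 5-7 fusion is cis to the stereocentre of step 4. The quaternary methyl carbon is set by the cis fusion that a bicyclo[3.2.0]heptane demands: the cyclobutane CH2 lies on the face of the ring-fusion hydrogen and the methyl on the other. The acetoxy carbon forms as a mixture, which does not matter because it becomes the aldehyde carbon. The step needs straight (bicyclo[3.2.0]) and not crossed (bicyclo[2.1.1]) closure, which the three-atom tether secures, and it needs the exocyclic and not an endocyclic enone to react, which the enol acetate secures. Light above 300 nm reaches only the enone band and spares the isolated alkene and the ester.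

Step 8
Reactants: 13 tricyclic acetoxycyclobutane photoadduct
Product: 15 2-[(1S,3aR,8aR)-1,4,4-trimethyl-8-oxodecahydroazulen-1-yl]acetaldehyde, via cyclobutanol 14 (not isolated)
Conditions: K2CO3, MeOH, 0 °C; pH 7 buffer
Reagents that add atoms: none
Why: Methanolysis of the acetate frees the cyclobutanolate, and ring strain drives retro-aldol cleavage of its bond to the ketone α-carbon. The enolate should be protonated from the face away from the gem-dimethyl-bearing ring carbon, which gives the cis ring fusion; the reaction is kept cold and short so that this centre does not equilibrate.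

Step 9
Reactants: 15 2-[(1S,3aR,8aR)-1,4,4-trimethyl-8-oxodecahydroazulen-1-yl]acetaldehyde
Product: 16 (3S,3aR,8aR)-3-(2,2-dimethoxyethyl)-3,8,8-trimethyloctahydroazulen-4(1H)-one (keto dimethyl acetal)
Conditions: HC(OMe)3, MeOH, PPTS (5 mol %), rt
Reagents that add atoms: methanol, CO; trimethyl orthoformate, COC(OC)OC
Why: Acid-catalysed acetalisation; the aldehyde reacts far faster than the hindered α-branched ketone, and the weak acid does not enolise the ketone.

Step 10
Reactants: 16 keto dimethyl acetal
Product: 17 2-[(1S,3aR,8aS)-1,4,4-trimethyl-8-methylidenedecahydroazulen-1-yl]acetaldehyde dimethyl acetal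
Conditions: Cp2TiMe2, toluene, 70 °C, dark
Reagents that add atoms: bis(cyclopentadienyl)dimethyltitanium (Cp2TiMe2), [CH3-].[CH3-].[cH-]1cccc1.[cH-]1cccc1.[Ti+4]
Why: Petasis methylenation: the titanium methylidene formed on heating adds to the ketone and collapses to the alkene without passing through an enolate, so the adjacent ring-fusion centre is kept. Acetals are inert to the reagent.

Step 11
Reactants: 17 methylene dimethyl acetal
Product: 18 (1R,3aR,8aS)-1-[(E)-2-methoxyethenyl]-1,4,4-trimethyl-8-methylidenedecahydroazulene
Conditions: Me3SiOTf, i-Pr2NEt, CH2Cl2, −20 °C → rt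
Reagents that add atoms: none
Why: The silyl triflate ionises the acetal to an oxocarbenium ion and the hindered amine removes the α-proton, the standard conversion of a dimethyl acetal into a methyl enol ether. The geometry is lost again in step 13.

Step 12
Reactants: 19 methyl (R)-2-hydroxybut-3-enoate; 20 tert-butyl acrylate
Product: 21 1-tert-butyl 5-methyl (2E,4R)-4-hydroxypent-2-enedioate
Conditions: second-generation Hoveyda–Grubbs catalyst (H2IMes)Cl2Ru(=CH-C6H4-2-O-i-Pr) (2 mol %), CH2Cl2, 40 °C
Reagents that add atoms: none
Why: Olefin cross-metathesis between an allylic alcohol and an acrylate, a pair that couples selectively to the E-enoate. The stereocentre is not touched.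

Step 13
Reactants: 18 methyl enol ether; 21 1-tert-butyl 5-methyl (2E,4R)-4-hydroxypent-2-enedioate
Product: 22 1-tert-butyl 5-methyl (2E,4R)-4-{2-bromo-1-methoxy-2-[(1R,3aR,8aS)-1,4,4-trimethyl-8-methylidenedecahydroazulen-1-yl]ethoxy}pent-2-enedioate (mixture at the CHBr and acetal carbons)
Conditions: NBS, 21 (1.5 equiv), CH2Cl2, −40 → 0 °C, dark
Reagents that add atoms: N-bromosuccinimide, O=C1CCC(=O)N1Br
Why: Bromoetherification: the enol ether takes up electrophilic bromine at the carbon next to the quaternary centre far faster than the 1,1-disubstituted alkene does, and alcohol 21 caps the oxocarbenium ion. The brominated carbon becomes planar in step 14 and the acetal carbon is re-set in step 15, so the mixture is used as such.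

Step 14
Reactants: 22 mixed bromoacetal
Product: 23 methyl 3-(2-tert-butoxy-2-oxoethyl)-5-methoxy-4-[(1R,3aR,8aS)-1,4,4-trimethyl-8-methylidenedecahydroazulen-1-yl]oxolane-2-carboxylate (2,3-trans and 3,4-cis; acetal carbon as a mixture)
Conditions: (Me3Si)3SiH, AIBN (0.2 equiv), toluene (0.02 M), 80 °C
Reagents that add atoms: none
Why: Ueno–Stork 5-exo-trig cyclisation of the α-bromoacetal radical onto the enoate β-carbon; the ester-stabilised radical is then reduced by the silane. In the chair transition state with the methyl ester on the carbinol carbon and the hydroazulenyl group on the radical carbon both pseudo-equatorial, the CH(CO2Me)/CH(arm) pair should come out trans and the bridge CH/CH(arm) pair cis, as the target requires.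

Step 15
Reactants: 23 oxolane methyl acetal
Product: 24 methyl (1S,5R,6R,8R)-3-oxo-8-[(1R,3aR,8aS)-1,4,4-trimethyl-8-methylidenedecahydroazulen-1-yl]-2,7-dioxabicyclo[3.2.1]octane-6-carboxylate
Conditions: Me3SiOTf, 2,6-di-tert-butyl-4-methylpyridine, CH2Cl2, −78 → −20 °C
Reagents that add atoms: none
Why: Lewis-acid ionisation of the methyl acetal gives the cyclic oxocarbenium ion, which the tert-butyl ester carbonyl captures with loss of isobutene, as in lactonisations of tert-butyl esters onto cations. The arm reaches only its own face, so both acetal epimers give the same cis-bridged acylal; the hindered pyridine takes up the acid and protects the methylene group.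

Step 16
Reactants: 24 bicyclic lactone
Product: 26 methyl (1S,4S,5S,6R,8R)-4-hydroxy-3-oxo-8-[(1R,3aR,8aS)-1,4,4-trimethyl-8-methylidenedecahydroazulen-1-yl]-2,7-dioxabicyclo[3.2.1]octane-6-carboxylate, via potassium lactone enolate 25 (not isolated)
Conditions: KN(SiMe3)2, THF, −78 °C; then 2-(phenylsulfonyl)-3-phenyloxaziridine, −78 °C; aqueous work-up
Reagents that add atoms: 2-(phenylsulfonyl)-3-phenyloxaziridine, O=S(=O)(c1ccccc1)N1OC1c1ccccc1
Why: Enolate hydroxylation with an N-sulfonyloxaziridine; the lactone CH2 is the most accessible acidic position. The oxidant should approach from the face away from the hydroazulenyl group on the one-carbon bridge, which places the new C–O bond on the side of the oxolane bridge as in the target.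

Step 17
Reactants: 26 α-hydroxy lactone
Product: 27 methyl (1S,4S,5R,6R,8R)-4-acetoxy-3-oxo-8-[(1R,3aR,8aS)-1,4,4-trimethyl-8-methylidenedecahydroazulen-1-yl]-2,7-dioxabicyclo[3.2.1]octane-6-carboxylate (target)
Conditions: Ac2O, pyridine, DMAP (5 mol %), CH2Cl2, 0 °C
Reagents that add atoms: acetic anhydride, CC(=O)OC(C)=O
Why: Acylation of the secondary alcohol under nucleophilic catalysis; no stereocentre is touched and the mild base spares the acylal.

## Compound list

1 | 3-methylcyclohex-2-en-1-one | CC1=CC(=O)CCC1 | starting material
2 | 3,3-dimethyl-1-(trimethylsilyloxy)cyclohex-1-ene | C[Si](C)(C)OC1=CC(C)(C)CCC1 | intermediate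
3 | 5,5-dimethyl-1-(trimethylsilyloxy)bicyclo[4.1.0]heptane (racemic) | C[Si](C)(C)OC12CC1C(C)(C)CCC2 | intermediate
4 | 3-chloro-4,4-dimethylcycloheptan-1-one (racemic, not isolated) | O=C1CC(Cl)C(C)(C)CCC1 | intermediate
5 | 4,4-dimethylcyclohept-2-en-1-one | O=C1C=CC(C)(C)CCC1 | intermediate
6 | 4-bromo-2-methylbut-1-ene | C=C(C)CCBr | starting material
7 | (3-methylbut-3-en-1-yl)magnesium bromide (not isolated) | C=C(C)CC[Mg]Br | intermediate
8 | bromomagnesium enolate of (3R)-4,4-dimethyl-3-(3-methylbut-3-en-1-yl)cycloheptan-1-one (not isolated) | Br[Mg]OC1=C[C@@H](CCC(C)=C)C(C)(C)CCC1 | intermediate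
9 | (3R)-4,4-dimethyl-3-(3-methylbut-3-en-1-yl)-1-(trimethylsilyloxy)cyclohept-1-ene | C[Si](C)(C)OC1=C[C@@H](CCC(C)=C)C(C)(C)CCC1 | intermediate
10 | lithium enolate of (3R)-4,4-dimethyl-3-(3-methylbut-3-en-1-yl)cycloheptan-1-one (not isolated) | [Li]OC1=C[C@@H](CCC(C)=C)C(C)(C)CCC1 | intermediate
11 | (3S,2Z)-2-(hydroxymethylene)-4,4-dimethyl-3-(3-methylbut-3-en-1-yl)cycloheptan-1-one | O=C1CCCC(C)(C)[C@H](CCC(C)=C)/C1=C/O | intermediate
12 | (3S,2E)-2-(acetoxymethylene)-4,4-dimethyl-3-(3-methylbut-3-en-1-yl)cycloheptan-1-one | O=C1CCCC(C)(C)[C@H](CCC(C)=C)/C1=C\OC(C)=O | intermediate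
13 | tricyclic photoadduct: the cycloheptanone α-carbon and the methyl-bearing carbon form the shared edge of a cis-fused bicyclo[3.2.0]heptane, cyclopentane cis-fused to the seven-membered ring, OAc on the cyclobutane carbon bonded to the α-carbon (both epimers) | O=C1CCCC(C)(C)[C@@H]2CC[C@@]3(C)CC(OC(C)=O)[C@@]123 | intermediate
14 | cyclobutanol corresponding to 13 (not isolated) | O=C1CCCC(C)(C)[C@@H]2CC[C@@]3(C)CC(O)[C@@]123 | intermediate
15 | 2-[(1S,3aR,8aR)-1,4,4-trimethyl-8-oxodecahydroazulen-1-yl]acetaldehyde (cis-fused; ring-fusion hydrogens and CH2CHO arm on one face, methyl on the other) | O=C1CCCC(C)(C)[C@@H]2CC[C@@](C)(CC=O)[C@H]12 | intermediate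
16 | dimethyl acetal of 15 | O=C1CCCC(C)(C)[C@@H]2CC[C@@](C)(CC(OC)OC)[C@H]12 | intermediate
17 | 2-[(1S,3aR,8aS)-1,4,4-trimethyl-8-methylidenedecahydroazulen-1-yl]acetaldehyde dimethyl acetal | C=C1CCCC(C)(C)[C@@H]2CC[C@@](C)(CC(OC)OC)[C@H]12 | intermediate
18 | (1R,3aR,8aS)-1-[(E)-2-methoxyethenyl]-1,4,4-trimethyl-8-methylidenedecahydroazulene (E/Z mixture acceptable) | C=C1CCCC(C)(C)[C@@H]2CC[C@@](C)(/C=C/OC)[C@H]12 | intermediate
19 | methyl (R)-2-hydroxybut-3-enoate | COC(=O)[C@H](O)C=C | starting material
20 | tert-butyl acrylate | C=CC(=O)OC(C)(C)C | starting material
21 | 1-tert-butyl 5-methyl (2E,4R)-4-hydroxypent-2-enedioate | COC(=O)[C@H](O)/C=C/C(=O)OC(C)(C)C | intermediate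
22 | mixed bromoacetal of 18 and 21 (CHBr and acetal carbons as mixtures) | C=C1CCCC(C)(C)[C@@H]2CC[C@@](C)(C(Br)C(OC)O[C@H](/C=C/C(=O)OC(C)(C)C)C(=O)OC)[C@H]12 | intermediate
23 | methyl 3-(2-tert-butoxy-2-oxoethyl)-5-methoxy-4-(hydroazulenyl)oxolane-2-carboxylate, 2,3-trans and 3,4-cis, acetal carbon both epimers | C=C1CCCC(C)(C)[C@@H]2CC[C@@](C)([C@@H]3C(OC)O[C@@H](C(=O)OC)[C@@H]3CC(=O)OC(C)(C)C)[C@H]12 | intermediate
24 | methyl (1S,5R,6R,8R)-3-oxo-8-[(1R,3aR,8aS)-1,4,4-trimethyl-8-methylidenedecahydroazulen-1-yl]-2,7-dioxabicyclo[3.2.1]octane-6-carboxylate | C=C1CCCC(C)(C)[C@@H]2CC[C@@](C)([C@@H]3[C@@H]4OC(=O)C[C@H]3[C@H](C(=O)OC)O4)[C@H]12 | intermediate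
25 | potassium enolate of lactone 24 (not isolated) | C=C1CCCC(C)(C)[C@@H]2CC[C@@](C)([C@@H]3[C@@H]4OC(O[K])=C[C@H]3[C@H](C(=O)OC)O4)[C@H]12 | intermediate
26 | methyl (1S,4S,5S,6R,8R)-4-hydroxy-3-oxo-8-[(1R,3aR,8aS)-1,4,4-trimethyl-8-methylidenedecahydroazulen-1-yl]-2,7-dioxabicyclo[3.2.1]octane-6-carboxylate | C=C1CCCC(C)(C)[C@@H]2CC[C@@](C)([C@@H]3[C@@H]4OC(=O)[C@@H](O)[C@H]3[C@H](C(=O)OC)O4)[C@H]12 | intermediate
27 | methyl (1S,4S,5R,6R,8R)-4-acetoxy-3-oxo-8-[(1R,3aR,8aS)-1,4,4-trimethyl-8-methylidenedecahydroazulen-1-yl]-2,7-dioxabicyclo[3.2.1]octane-6-carboxylate | C=C1CCCC(C)(C)[C@@H]2CC[C@@](C)([C@@H]3[C@@H]4OC(=O)[C@@H](OC(C)=O)[C@H]3[C@H](C(=O)OC)O4)[C@H]12 | target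

## Step count and least certain steps

Total: 17 steps. Longest linear sequence: 16 steps (steps 1–11 and 13–17); step 12 is a one-step branch.

**Step 7 (key step).** The triplet of the exocyclic enone may relax by twisting about its C=C bond (E/Z isomerisation), or the enol ester may undergo a light-induced 1,3-acyl shift faster than the alkene is captured. The intermediate biradical may also close in the crossed sense because the attacked alkene carbon is disubstituted.
- Fallback: set out from 11 and irradiate the hydrogen-bonded enol itself under the same light, the original form of the De Mayo reaction. The chelate ring holds the enone planar, so twisting is no longer a decay channel and no acyl group is present to migrate. The cyclobutanol 14 opens in the flask, and the route is rejoined at 15.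

**Step 14.** The radical carbon carries a very large tertiary-alkyl group. It may turn pseudo-axial to avoid the ester-bearing alkene terminus, so that bonding occurs on the other face of the radical and the bridge carbon forms with the wrong configuration relative to the new CH. This cis/trans choice is the least secure stereochemical point of the route.
- Fallback: set out from 22 and accept the cyclisation mixture of 23 and its bridge-carbon epimer F1. Both are converted with Me3SiOTf and i-Pr2NEt at −20 °C into the one 2,3-dihydrofuran F2, which erases the bridge stereocentre. Catalytic camphorsulfonic acid in CH2Cl2 at 0 °C then protonates the enol ether, and the tert-butyl ester closes onto the cation with loss of isobutene. Protonation is expected on the face away from the ester arm, and ring closure is reversible under the acid, so the more stable bicycle should accumulate. That is the one with the hydroazulenyl group turned away from the ester-bearing oxolane bridge, and the route is rejoined at 24.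

**Step 8.** The enolate released by the retro-aldol may be protonated on the wrong face, or carbonate in methanol may equilibrate the new α-centre toward the trans-fused ketone before the aldehyde is masked.
- Fallback: set out from 11 and make the benzyl enol carbonate F3 (benzyl chloroformate, Et3N). Irradiate it as in step 7 to the photoadduct F4 and remove the carbonate by hydrogenolysis (H2, Pd/C, ethyl acetate); F4 has no alkene. The free cyclobutanol opens under neutral conditions, the enol ketonises without base, and the product cannot equilibrate afterwards. The route is rejoined at 15.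

**Step 11.** The oxocarbenium ion may be captured by the nearby 1,1-disubstituted alkene (Prins closure to a six-membered ring) before the amine removes the hindered α-proton.
- Fallback: set out from 17 and avoid any free oxocarbenium ion in an aprotic medium.
  - Hydrolyse the acetal (PPTS, wet acetone) to the aldehyde F5.
  - Silylate with t-BuMe2SiOTf and Et3N to the silyl enol ether F6.
  - Brominate with NBS at −78 °C to the α-bromo aldehyde F7.
  - Acetalise in methanol (HC(OMe)3, PPTS), where the solvent traps the cation at once, to the α-bromo dimethyl acetal F8.
  - Exchange one methoxy group for alcohol 21 through the collidinium salt (Et3SiOTf, 2,4,6-collidine, then 21).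
  - The route is rejoined at 22.

**Step 4.** The β-carbon is neopentyl. Transfer of the butenyl group from the chiral copper complex may be slow, so that uncatalysed or 1,2-addition erodes the enantiomeric purity.
- Fallback: set out from 5 and run the addition with CuBr·SMe2 alone to the racemic silyl enol ether F9. Dehydrogenate F9 with IBX and 4-methoxypyridine N-oxide to the β-substituted enone F10. Set the stereocentre by copper hydride conjugate reduction (CuCl, NaO-t-Bu, (S)-p-Tol-BINAP or its enantiomer, Ph2SiH2), in which only a hydrogen has to reach the hindered carbon. The resulting diphenylsilyl enol ether F11 is cleaved with MeLi, and the route is rejoined at lithium enolate 10.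

**Step 16.** The base may also remove the proton α to the methyl ester, which would epimerise that centre, or the lactone enolate may expel the acetal oxygen. Face selectivity could also be lower than expected.
- Fallback: set out from 23 and introduce the oxygen before the bicycle is closed. The tert-butyl ester enolate (LiN(i-Pr)2, −78 °C) is hydroxylated under reagent control with an enantiopure (camphorsulfonyl)oxaziridine to the α-hydroxy ester F12. This is acetylated (Ac2O, pyridine, DMAP) to F13, and the lactonisation of step 15 then gives 27 directly.

## Further compounds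

F0 | step 7 | none | none
F1 | step 14 | bridge-carbon epimer of 23 (3,4-trans oxolane) | C=C1CCCC(C)(C)[C@@H]2CC[C@@](C)([C@H]3C(OC)O[C@@H](C(=O)OC)[C@@H]3CC(=O)OC(C)(C)C)[C@H]12
F2 | step 14 | methyl 3-(2-tert-butoxy-2-oxoethyl)-4-[(1R,3aR,8aS)-1,4,4-trimethyl-8-methylidenedecahydroazulen-1-yl]-2,3-dihydrofuran-2-carboxylate (2,3-trans) | C=C1CCCC(C)(C)[C@@H]2CC[C@@](C)(C3=CO[C@@H](C(=O)OC)[C@@H]3CC(=O)OC(C)(C)C)[C@H]12
F3 | step 8 | benzyl enol carbonate of 11 | O=C1CCCC(C)(C)[C@H](CCC(C)=C)/C1=C\OC(=O)OCc1ccccc1
F4 | step 8 | photoadduct of F3 (benzyl carbonate analogue of 13) | O=C1CCCC(C)(C)[C@@H]2CC[C@@]3(C)CC(OC(=O)OCc4ccccc4)[C@@]123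
F5 | step 11 | 2-[(1S,3aR,8aS)-1,4,4-trimethyl-8-methylidenedecahydroazulen-1-yl]acetaldehyde | C=C1CCCC(C)(C)[C@@H]2CC[C@@](C)(CC=O)[C@H]12
F6 | step 11 | tert-butyldimethylsilyl enol ether of F5 | C=C1CCCC(C)(C)[C@@H]2CC[C@@](C)(/C=C/O[Si](C)(C)C(C)(C)C)[C@H]12
F7 | step 11 | α-bromo aldehyde from F6 (CHBr as a mixture) | C=C1CCCC(C)(C)[C@@H]2CC[C@@](C)(C(Br)C=O)[C@H]12
F8 | step 11 | dimethyl acetal of F7 | C=C1CCCC(C)(C)[C@@H]2CC[C@@](C)(C(Br)C(OC)OC)[C@H]12
F9 | step 4 | racemic 4,4-dimethyl-3-(3-methylbut-3-en-1-yl)-1-(trimethylsilyloxy)cyclohept-1-ene | C[Si](C)(C)OC1=CC(CCC(C)=C)C(C)(C)CCC1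
F10 | step 4 | 4,4-dimethyl-3-(3-methylbut-3-en-1-yl)cyclohept-2-en-1-one | O=C1C=C(CCC(C)=C)C(C)(C)CCC1
F11 | step 4 | (3R)-1-(diphenylsilyloxy)-4,4-dimethyl-3-(3-methylbut-3-en-1-yl)cyclohept-1-ene | c1ccc(cc1)[SiH](OC1=C[C@@H](CCC(C)=C)C(C)(C)CCC1)c1ccccc1
F12 | step 16 | α-hydroxy tert-butyl ester from 23 | C=C1CCCC(C)(C)[C@@H]2CC[C@@](C)([C@@H]3C(OC)O[C@@H](C(=O)OC)[C@@H]3[C@H](O)C(=O)OC(C)(C)C)[C@H]12
F13 | step 16 | acetate of F12 | C=C1CCCC(C)(C)[C@@H]2CC[C@@](C)([C@@H]3C(OC)O[C@@H](C(=O)OC)[C@@H]3[C@H](OC(C)=O)C(=O)OC(C)(C)C)[C@H]12
A1 | alternative 1 | open-chain allene–vinylcyclopropane with the quaternary carbon between the two units | C=C=C[C@](C)(CCO[Si](C)(C)C(C)(C)C)CC/C=C(\C)C1CC1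
A2 | alternative 1 | cis-bicyclo[5.3.0]decadiene with exocyclic methylene, ring methyl alkene and silyloxyethyl arm | C=C1CCC=C(C)[C@@H]2CC[C@@](C)(CCO[Si](C)(C)C(C)(C)C)[C@H]12
A3 | alternative 2 | ethyl bromoacetal analogue of 22 | C=C1CCCC(C)(C)[C@@H]2CC[C@@](C)(C(Br)C(OCC)O[C@H](/C=C/C(=O)OC(C)(C)C)C(=O)OC)[C@H]12
A4 | alternative 2 | 2-ethoxyoxolane with hydroazulene, tert-butyl acetate arm and methyl ester | C=C1CCCC(C)(C)[C@@H]2CC[C@@](C)([C@@H]3C(OCC)O[C@@H](C(=O)OC)[C@@H]3CC(=O)OC(C)(C)C)[C@H]12
A5 | alternative 3 | Se-phenyl 5-methyl-5-[(1R)-3-methylcyclopent-2-en-1-yl]hexaneselenoate | O=C([Se]c1ccccc1)CCCC(C)(C)[C@H]1C=C(C)CC1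
A6 | alternative 3 | 2-acetoxy-4-[2-methoxy-2-oxo-1-(triethylsilyloxy)ethyl]cyclopent-2-en-1-one | CC(=O)OC1=C[C@H]([C@@H](O[Si](CC)(CC)CC)C(=O)OC)CC1=O
A7 | alternative 3 | cis-hydroazulenone carrying the acetoxy cyclopentanone on its quaternary carbon | O=C1CCCC(C)(C)[C@@H]2CC[C@@](C)([C@@H]3C(OC(C)=O)C(=O)C[C@H]3[C@@H](O[Si](CC)(CC)CC)C(=O)OC)[C@H]12
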